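Target in this flask forms from reagent that first has to cross out of the second phase.

starting material 0.27 M; reagent in the second phase 0.270 M; protic impurity 0.0135 M; time 10 min; volume of the second phase over the first 1.0

    target ⇌ product in the second phase, rate k1*([target] - [product in the second phase]/K1) per volume of the first phase (K1 = 0.40, k1 = 0.0306 s⁻¹)
    reagent in the reaction phase ⇌ reagent in the second phase, rate k2*([reagent in the reaction phase] - [reagent in the second phase]/K2) per volume of the first phase (K2 = 2.11, k2 = 9.05 × 10⁻⁴ s⁻¹)
    starting material + reagent in the reaction phase → target (k3 = 0.0197 L mol⁻¹ s⁻¹)
    starting material + protic impurity → quenched substrate (k4 = 0.167 L mol⁻¹ s⁻¹)
    reagent in the reaction phase + target → over-reaction product (k5 = 0.00322 L mol⁻¹ s⁻¹)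
    starting material ⇌ dormant form (K6 = 1.0, k6 = 0.00208 s⁻¹)
    target → decomposed product (k7 = 0.00116 s⁻¹)

- target and product in the second phase together at 10 min, in percent of the starting material charged
- the change that raises the amount of target and product in the second phase together at 10 min, in percent of the starting material charged most ("none" if none brings more than 2 percentage points) (autumn / winter / dusk / none)
- amount of target and product in the second phase together at 10 min, in percent of the starting material charged, after autumn

- what is said of target includes product in the second phase
- in the second phase: reagent in the second phase, product in the second phase; everything else is in the first
- charges count per volume of the first phase; a concentration in a rate is the amount of a species over the volume of its own phase; every rate counts per litre of the first phase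
- run time (flask): 10 min

Turn the question round: for most of the starting material to become target, the reagent crossing during the run would have to approach the whole charge. From the full second phase reagent enters at 0.0257 min⁻¹; this feed, the crossing rate in fractions of the starting material charged, delivers 0.257 of the charge over the run, a quarter. The reckoning starts from this feed and then follows what becomes of the reagent that enters.

Starting material and dormant form tend to equal shares, and the protic impurity can take 0.0500 of the charge. Half of the remainder, held steady, makes reagent consumption pseudo-first-order at 0.152 min⁻¹. Reagent returns to the second phase at 0.0543 min⁻¹, slower than that, so it stays 4.86 min and a fraction 0.739 of it reacts. That stay leaves an effective feeding time of 5.76 min, and the fraction of the charge formed as target is 0.109.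

Target equilibrates between the phases in 0.156 min, far shorter than the run, which leaves 0.714 of it in the first phase. With a mean age of 3.33 min there, a fraction 0.834 survives decomposition. This gives 9.11%.

Winter doubles the feed and keeps the stay; dusk doubles the feed but shortens the stay to 3.84 min; autumn touches the short crossing time of target. The choice is winter, and autumn leaves 9.25%.

The forecast gave 9.3%, winter and 9.3% after autumn, holding that “Reagent supply is limiting”.

The simulation gives 8.53%, 8.54% after autumn, and winter as the best change, worth 7.3 percentage points against 4.9 points for dusk and 0.011 points for autumn.

In this flask at 10.0 min, reagent in the reaction phase is made 1.23 times faster than it is used up, each step taken net, while target and decomposed product together hold 0.409 of the feed multiplied by the time. The neighbour flask, left until 25 min, holds 15.5% target, all its forms counted, and 11.6% decomposed product, which is 0.422 of the feed multiplied by its time.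

The constants used here stand for no real mixture; the flask was simulated.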